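I judge these flasks by one number, the site share: incoming ligand per complex present while the ligand lasts, divided by the 3 exchangeable places. If each exchange is first order in ligand, integrating that rate gives every place the same exposure. If the places also fill alike and independently, the three-exchanged share is the cube of the site share, and the unexchanged share is the cube of its remainder.

| flask | starting complex | incoming ligand | scavenger | remark | time |
|---|---|---|---|---|---|
| ochre | 0.050 M | 1.1 equiv | 1.5 equiv | run made earlier |  |
| teal | 0.050 M | 1.1 equiv | 2.1 equiv | run made earlier |  |
| amber | 0.050 M | 1.1 equiv | 3.3 equiv | run made earlier |  |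
| blue | 0.075 M | 1.1 equiv | 1.5 equiv | run made earlier |  |
| noon | 0.050 M | 1.10 equiv | 1.50 equiv | everything together at the start | 4.0 min |
| midnight | 0.050 M | 1.10 equiv (fed, over 2.5 min) | 1.50 equiv | all else is in the flask from the start; the feed brings no volume worth counting | 4.0 min |
| autumn | 0.050 M (in portions, 2, over 2.5 min) | 1.10 equiv | 1.50 equiv | first portion at the start, last at 2.5 min | 4.0 min |
| summer | 0.050 M (fed, over 2.5 min) | 1.10 equiv | 1.50 equiv | all else is in the flask from the start; the feed brings no volume worth counting | 4.0 min |

| run | time / min | complex with three exchanged / % | complex with two exchanged / % |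
|---|---|---|---|
| ochre | 0.200 | 3.5 | 11.8 |
| ochre | 0.333 | 4.1 | 14.5 |
| ochre | 0.417 | 5.1 | 17.0 |
| ochre | 0.667 | 7.1 | 18.6 |
| ochre | 1.00 | 7.4 | 17.5 |
| ochre | 1.50 | 7.3 | 18.1 |
| ochre | 2.50 | 8.6 | 18.4 |
| teal | 0.417 | 6.3 | 14.8 |
| teal | 0.667 | 5.6 | 19.3 |
| teal | 0.833 | 7.9 | 19.2 |
| teal | 1.33 | 5.8 | 19.9 |
| teal | 2.00 | 6.9 | 20.9 |
| teal | 3.00 | 8.2 | 18.1 |
| teal | 5.00 | 5.4 | 17.6 |
| amber | 0.250 | 3.2 | 13.8 |
| amber | 0.667 | 7.4 | 19.5 |
| amber | 1.33 | 7.6 | 20.2 |
| amber | 2.00 | 9.2 | 17.4 |
| amber | 3.00 | 8.6 | 20.2 |
| amber | 4.00 | 8.9 | 19.3 |
| amber | 5.00 | 5.9 | 18.9 |
| blue | 0.417 | 5.4 | 17.8 |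
| blue | 1.33 | 8.9 | 18.4 |
| blue | 2.00 | 8.7 | 18.8 |
| blue | 3.00 | 9.2 | 19.5 |
| blue | 5.00 | 9.4 | 19.2 |

(standard deviation of a reading: 1 percentage point)

- the numbers in the tables scatter by 1 percentage point (one standard deviation)

- which flask leads in amount of complex with three exchanged, in percent of the starting complex charged ("all alike" within 1.5 percentage points) (noon / midnight / autumn / summer / all alike)
- how much complex with three exchanged is there at the end, in percent of the starting complex charged: noon
- how much complex with three exchanged is there at the end, in percent of the starting complex charged: midnight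
- how much complex with three exchanged is there at the end, in percent of the starting complex charged: autumn
- how much complex with three exchanged is there at the end, in percent of the starting complex charged: summer

The last 3 readings of each run average 7.88% three-exchanged and 18.9% two-exchanged, with scavenger from 1.50 equiv to 3.3 equiv.

I take the incoming ligand as limiting reagent and reach the noon starting complex by two ways. The ligand balance leaves 48.6% one-exchanged, so 24.6% starting complex. The site share of 0.367 gives 25.4%, and these agree.

They part on the three-exchanged complex: the cube gives 4.93% against the reading of 7.88%. The gap of 2.9 percentage points is larger than the scatter of one reading, so the cube is what cheats: the readings do not fit places that fill alike. I keep the cube as my low estimate, and the cube times the read ratio 1.60 as my high estimate.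

Midnight has the same site share as noon, so I expect the noon level there. The second autumn portion comes at 2.5 min, later than the 1.00 min by which the ochre run reads its level, so I count the ligand on the first portion: site share 0.733, which gives autumn estimates of 19.7% and 31.5% of the charge. The low estimate for autumn already stands above the level read in the earlier runs. For summer I reckon no share of my own and place it near autumn.

The forecast names autumn, with noon 8%, midnight 8%, autumn 24% and summer 23%, and for midnight it reasons: “Every step is first order in ligand, so the split depends only on ligand consumed. Midnight therefore equals noon.”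

The flasks give noon 8.02%, midnight 7.40%, autumn 22.9% and summer 20.7%, so autumn leads. Autumn ends with 49.2% starting complex, close to the last portion of 50.0%. Its result lies between the low site-share estimate 19.7% and the high one 31.5% . The forecast's midnight figure would be wrong in a run with scavenger down at 0.588 equiv, all else held, where the midnight answer has moved by 5 points.

    scavenger + leaving ligand → scavenged by-product (k = 47.3 M⁻¹ s⁻¹)
    complex with one exchanged + incoming ligand ⇌ leaving ligand + complex with two exchanged (K = 0.300, k = 1.25 M⁻¹ s⁻¹)
    leaving ligand → by-product carried off (k = 0.0284 s⁻¹)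
    complex with two exchanged + incoming ligand ⇌ leaving ligand + complex with three exchanged (K = 0.910, k = 1.45 M⁻¹ s⁻¹)
    starting complex + incoming ligand ⇌ leaving ligand + complex with one exchanged (K = 1.13, k = 2.56 M⁻¹ s⁻¹)
    leaving ligand + starting complex ⇌ idle adduct, settled at all times (K = 200 M⁻¹)

For midnight with 1.90 equiv of incoming ligand, the site share is 0.633, so my estimates are 25.4% and 40.6% three-exchanged. The computed flask gives 36.1% , with 6.17% of its incoming ligand still there at the end.

The numbers in the tables come from a simulation for an exercise.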